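## Retrosynthetic overview

1. Brevipolide I ⇐ acyclic (Z)-enoate 23. HF removes two silyl ethers and C5–OH lactonises, so the dihydropyranone is the second ring and is formed last; the (Z)-cinnamate is put on C11–OH one step earlier.
2. The (Z)-enoate ⇐ the allyl group of cyclopropyl ketone 15 (ozonolysis, then Still–Gennari olefination).
3. Key step, cyclopropane (first ring): the C7–C9 bond is made by 3-exo-tet alkylation of the C9 ketone enolate on a C7 secondary bromide, not by carbenoid cyclopropanation of an allylic alcohol. C7 is relayed from one epoxide by double inversion and C9 follows as the trans centre.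
4. Bromide 13 ⇐ C7-selective bromide opening of the erythro trans-epoxy alcohol 11 ⇐ matched Sharpless epoxidation of dienol 10 ⇐ catalytic asymmetric allylboration of enal 8.
5. Enal 8 ⇐ cross-metathesis of crotonaldehyde with butenyl ketone 6 ⇐ Weinreb amide of ethyl (S)-lactate.

Assumption: atoms are numbered C1 (lactone C=O) to C12 (lactate CH3), with C8 the cyclopropane CH2; the SMILES is read as 5R,6S,7S,9S,11S with a trans-cyclopropane and a (Z)-cinnamate.

## Route

Step 1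
Reactants: 1 ethyl (S)-lactate; 2 N,O-dimethylhydroxylamine hydrochloride
Product: 3 (S)-2-hydroxy-N-methoxy-N-methylpropanamide
Conditions: 2 (2.5 equiv), iPrMgCl (5 equiv), THF, -20 to 0 °C; aq NH4Cl
Reagents that add atoms: none
Why: Weinreb amidation of the ester by the chloromagnesium amide of MeNHOMe (the lactate OH is carried as its magnesium alkoxide), which leaves the C11 stereocentre from the chiral pool untouched.

Step 2
Reactants: 3 (S)-2-hydroxy-N-methoxy-N-methylpropanamide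
Product: 4 (S)-N-methoxy-N-methyl-2-[(triethylsilyl)oxy]propanamide
Conditions: Et3SiCl, imidazole, CH2Cl2, 0 °C to rt
Reagents that add atoms: chlorotriethylsilane, CC[Si](Cl)(CC)CC
Why: Standard imidazole-promoted O-silylation; the TES ether survives the later base and metal chemistry yet can be removed before the TBS ethers.

Step 3
Reactants: 4 (S)-N-methoxy-N-methyl-2-[(triethylsilyl)oxy]propanamide; 5 but-3-en-1-ylmagnesium bromide
Product: 6 (S)-2-[(triethylsilyl)oxy]hept-6-en-3-one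
Conditions: 5 (1.5 equiv, 0.5 M in THF), THF, 0 °C; aq NH4Cl
Reagents that add atoms: none
Why: Weinreb ketone synthesis, in which the chelated tetrahedral magnesium adduct stops at the ketone stage and C11 is not epimerised.

Step 4
Reactants: 6 (S)-2-[(triethylsilyl)oxy]hept-6-en-3-one; 7 (E)-but-2-enal
Product: 8 (S,E)-6-oxo-7-[(triethylsilyl)oxy]oct-2-enal
Conditions: second-generation Hoveyda-Grubbs catalyst RuCl2(H2IMes)(=CH-C6H4-2-OiPr) (3 mol %), 7 (5 equiv), CH2Cl2, 40 °C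
Reagents that add atoms: none
Why: Olefin cross-metathesis of a terminal alkene with an electron-poor partner gives the thermodynamically favoured (E)-enal and tolerates the ketone and the silyl ether.

Step 5
Reactants: 8 (S,E)-6-oxo-7-[(triethylsilyl)oxy]oct-2-enal; 9 allylboronic acid pinacol ester
Product: 10 (2S,6E,8R)-8-hydroxy-2-[(triethylsilyl)oxy]undeca-6,10-dien-3-one
Conditions: (R)-TRIP (5 mol %), 9 (1.2 equiv), toluene, -30 °C; aq NaHCO3
Reagents that add atoms: none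
Why: Chiral-phosphoric-acid-catalysed allylboration through a closed chair transition state in which (R)-TRIP exposes the Re face of the aldehyde, setting C5 as R, while the ketone is inert to the allylboronate at -30 °C.

Step 6
Reactants: 10 (2S,6E,8R)-8-hydroxy-2-[(triethylsilyl)oxy]undeca-6,10-dien-3-one
Product: 11 (S)-5-[(2R,3R)-3-[(R)-1-hydroxybut-3-en-1-yl]oxiran-2-yl]-2-[(triethylsilyl)oxy]pentan-3-one
Conditions: Ti(OiPr)4 (10 mol %), D-(-)-DIPT (12 mol %), t-BuOOH (2 equiv, in decane), 4 Å MS, CH2Cl2, -20 °C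
Reagents that add atoms: tert-butyl hydroperoxide, CC(C)(C)OO
Why: Sharpless asymmetric epoxidation in the matched sense, where D-(-)-DIPT gives the (R,R)-trans-epoxide erythro to the (5R)-carbinol and so sets the C6–O configuration of the target, any (5S)-epimer from step 5 is the slow mismatched substrate, and the isolated terminal alkene is inert.

Step 7
Reactants: 11 (S)-5-[(2R,3R)-3-[(R)-1-hydroxybut-3-en-1-yl]oxiran-2-yl]-2-[(triethylsilyl)oxy]pentan-3-one
Product: 12 (2S,6S,7R,8R)-6-bromo-7,8-dihydroxy-2-[(triethylsilyl)oxy]undec-10-en-3-one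
Conditions: Li2NiBr4 (0.4 M in THF, 2 equiv), THF, 0 °C to rt; pH 7 phosphate buffer
Reagents that add atoms: dilithium tetrabromonickelate Li2NiBr4, [Li+].[Li+].[Ni+2].[Br-].[Br-].[Br-].[Br-]
Why: SN2 opening of a 2,3-epoxy alcohol by soft bromide at the carbon remote from the carbinol (C7, because C6 is deactivated by the C5–O bond and the metal bridges C5–OH and the epoxide oxygen), with inversion at C7 and retention of the C6–O bond.

Step 8
Reactants: 12 (2S,6S,7R,8R)-6-bromo-7,8-dihydroxy-2-[(triethylsilyl)oxy]undec-10-en-3-one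
Product: 13 (2S,6S,7R,8R)-6-bromo-7,8-bis[(tert-butyldimethylsilyl)oxy]-2-[(triethylsilyl)oxy]undec-10-en-3-one
Conditions: TBSOTf (3 equiv), 2,6-lutidine (5 equiv), CH2Cl2, -78 to 0 °C
Reagents that add atoms: tert-butyldimethylsilyl trifluoromethanesulfonate, CC(C)(C)[Si](C)(C)OS(=O)(=O)C(F)(F)F
Why: Silyl triflate/lutidine silylation of both secondary alcohols, which also stops the bromohydrin from closing back to the epoxide in the basic key step.

Step 9
Reactants: 13 (2S,6S,7R,8R)-6-bromo-7,8-bis[(tert-butyldimethylsilyl)oxy]-2-[(triethylsilyl)oxy]undec-10-en-3-one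
Product: 15 (S)-1-[(1S,2S)-2-[(1S,2R)-1,2-bis[(tert-butyldimethylsilyl)oxy]pent-4-en-1-yl]cyclopropyl]-2-[(triethylsilyl)oxy]propan-1-one, via lithium enolate 14 (not isolated)
Conditions: LiN(SiMe3)2 (1.15 equiv), THF, -78 °C; then DMPU, -78 to 0 °C; aq NH4Cl
Reagents that add atoms: none
Why: Intramolecular enolate alkylation (1,3-elimination of a γ-bromo ketone) in which kinetic deprotonation takes the C9 methylene rather than the hindered silyloxy methine C11, the Baldwin-favoured 3-exo-tet C-alkylation inverts C7 a second time (making it S), and the acyl group takes the trans position on the new ring, fixing C9 as S.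

Step 10
Reactants: 15 (S)-1-[(1S,2S)-2-[(1S,2R)-1,2-bis[(tert-butyldimethylsilyl)oxy]pent-4-en-1-yl]cyclopropyl]-2-[(triethylsilyl)oxy]propan-1-one
Product: 17 (3R,4S)-3,4-bis[(tert-butyldimethylsilyl)oxy]-4-[(1S,2S)-2-[(S)-2-[(triethylsilyl)oxy]propanoyl]cyclopropyl]butanal, via ozonide 16 (not isolated)
Conditions: O3, CH2Cl2, -78 °C; then PPh3, -78 °C to rt
Reagents that add atoms: ozone, [O-][O+]=O
Why: Ozonolysis with reductive work-up cleaves the only C=C bond in the molecule to the β-silyloxy aldehyde without touching the cyclopropane, ketone or silyl ethers.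

Step 11
Reactants: 17 (3R,4S)-3,4-bis[(tert-butyldimethylsilyl)oxy]-4-[(1S,2S)-2-[(S)-2-[(triethylsilyl)oxy]propanoyl]cyclopropyl]butanal; 18 methyl bis(2,2,2-trifluoroethyl)phosphonoacetate
Product: 19 methyl (2Z,5R,6S)-5,6-bis[(tert-butyldimethylsilyl)oxy]-6-[(1S,2S)-2-[(S)-2-[(triethylsilyl)oxy]propanoyl]cyclopropyl]hex-2-enoate
Conditions: 18 (1.3 equiv), KN(SiMe3)2 (1.25 equiv), 18-crown-6, THF, -78 °C
Reagents that add atoms: none
Why: Still–Gennari variant of the Horner–Wadsworth–Emmons reaction, where the trifluoroethyl phosphonate eliminates fast and irreversibly to the (Z)-enoate and the stabilised anion attacks the aldehyde but not the hindered ketone.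

Step 12
Reactants: 19 methyl (2Z,5R,6S)-5,6-bis[(tert-butyldimethylsilyl)oxy]-6-[(1S,2S)-2-[(S)-2-[(triethylsilyl)oxy]propanoyl]cyclopropyl]hex-2-enoate
Product: 20 methyl (2Z,5R,6S)-5,6-bis[(tert-butyldimethylsilyl)oxy]-6-[(1S,2S)-2-[(S)-2-hydroxypropanoyl]cyclopropyl]hex-2-enoate
Conditions: PPTS (0.2 equiv), MeOH/CH2Cl2 1:4, 0 °C
Reagents that add atoms: none
Why: Acid-catalysed methanolysis is far faster for the TES ether than for the two hindered TBS ethers, so only the C11 hydroxyl is released.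

Step 13
Reactants: 21 3-(4-methoxyphenyl)prop-2-ynoic acid
Product: 22 (Z)-3-(4-methoxyphenyl)prop-2-enoic acid
Conditions: H2 (1 atm), Pd/CaCO3 poisoned with Pb(OAc)2 (Lindlar catalyst), quinoline, EtOAc, rt, dark
Reagents that add atoms: none
Why: Lindlar semihydrogenation adds H2 syn to the alkyne on the poisoned palladium surface and stops at the (Z)-alkene.

Step 14
Reactants: 20 methyl (2Z,5R,6S)-5,6-bis[(tert-butyldimethylsilyl)oxy]-6-[(1S,2S)-2-[(S)-2-hydroxypropanoyl]cyclopropyl]hex-2-enoate; 22 (Z)-3-(4-methoxyphenyl)prop-2-enoic acid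
Product: 23 methyl (2Z,5R,6S)-5,6-bis[(tert-butyldimethylsilyl)oxy]-6-[(1S,2S)-2-[(S)-2-{[(Z)-3-(4-methoxyphenyl)prop-2-enoyl]oxy}propanoyl]cyclopropyl]hex-2-enoate
Conditions: EDCI·HCl (1.5 equiv), DMAP (0.2 equiv), CH2Cl2, 0 °C, dark
Reagents that add atoms: none
Why: Carbodiimide (Steglich) esterification acylates the only free hydroxyl with retention at C11, and low temperature, little DMAP and exclusion of light keep the cinnamate Z.

Step 15
Reactants: 23 methyl (2Z,5R,6S)-5,6-bis[(tert-butyldimethylsilyl)oxy]-6-[(1S,2S)-2-[(S)-2-{[(Z)-3-(4-methoxyphenyl)prop-2-enoyl]oxy}propanoyl]cyclopropyl]hex-2-enoate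
Product: 25 brevipolide I, (S)-1-[(1S,2S)-2-[(S)-hydroxy[(R)-6-oxo-3,6-dihydro-2H-pyran-2-yl]methyl]cyclopropyl]-1-oxopropan-2-yl (Z)-3-(4-methoxyphenyl)prop-2-enoate, via dihydroxy ester 24 (not isolated)
Conditions: 48% aq HF, MeCN, 0 °C to rt
Reagents that add atoms: none
Why: HF cleaves both TBS ethers and the freed C5–OH undergoes acid-promoted 6-exo-trig transesterification onto the (Z)-enoate, whereas C6–OH could only form a seven-membered ring and stays free.

## Compound list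

1 | ethyl (S)-lactate | C[C@H](O)C(=O)OCC | starting material
2 | N,O-dimethylhydroxylamine hydrochloride | CNOC.Cl | starting material
3 | (S)-2-hydroxy-N-methoxy-N-methylpropanamide | C[C@H](O)C(=O)N(C)OC | intermediate
4 | (S)-N-methoxy-N-methyl-2-[(triethylsilyl)oxy]propanamide | C[C@H](O[Si](CC)(CC)CC)C(=O)N(C)OC | intermediate
5 | but-3-en-1-ylmagnesium bromide | C=CCC[Mg]Br | starting material
6 | (S)-2-[(triethylsilyl)oxy]hept-6-en-3-one | C[C@H](O[Si](CC)(CC)CC)C(=O)CCC=C | intermediate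
7 | (E)-but-2-enal (crotonaldehyde) | C/C=C/C=O | starting material
8 | (S,E)-6-oxo-7-[(triethylsilyl)oxy]oct-2-enal | C[C@H](O[Si](CC)(CC)CC)C(=O)CC/C=C/C=O | intermediate
9 | allylboronic acid pinacol ester | C=CCB1OC(C)(C)C(C)(C)O1 | starting material
10 | (2S,6E,8R)-8-hydroxy-2-[(triethylsilyl)oxy]undeca-6,10-dien-3-one | C[C@H](O[Si](CC)(CC)CC)C(=O)CC/C=C/[C@H](O)CC=C | intermediate
11 | (S)-5-[(2R,3R)-3-[(R)-1-hydroxybut-3-en-1-yl]oxiran-2-yl]-2-[(triethylsilyl)oxy]pentan-3-one (trans-epoxide, erythro to the carbinol) | C[C@H](O[Si](CC)(CC)CC)C(=O)CC[C@H]1O[C@@H]1[C@H](O)CC=C | intermediate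
12 | (2S,6S,7R,8R)-6-bromo-7,8-dihydroxy-2-[(triethylsilyl)oxy]undec-10-en-3-one | C[C@H](O[Si](CC)(CC)CC)C(=O)CC[C@H](Br)[C@H](O)[C@H](O)CC=C | intermediate
13 | (2S,6S,7R,8R)-6-bromo-7,8-bis[(tert-butyldimethylsilyl)oxy]-2-[(triethylsilyl)oxy]undec-10-en-3-one | C[C@H](O[Si](CC)(CC)CC)C(=O)CC[C@H](Br)[C@H](O[Si](C)(C)C(C)(C)C)[C@H](O[Si](C)(C)C(C)(C)C)CC=C | intermediate
14 | lithium (Z)-enolate of 13 (C3=C4 enolate) | C[C@H](O[Si](CC)(CC)CC)/C(O[Li])=C/C[C@H](Br)[C@H](O[Si](C)(C)C(C)(C)C)[C@H](O[Si](C)(C)C(C)(C)C)CC=C | intermediate (not isolated)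
15 | (S)-1-[(1S,2S)-2-[(1S,2R)-1,2-bis[(tert-butyldimethylsilyl)oxy]pent-4-en-1-yl]cyclopropyl]-2-[(triethylsilyl)oxy]propan-1-one | C[C@H](O[Si](CC)(CC)CC)C(=O)[C@H]1C[C@@H]1[C@H](O[Si](C)(C)C(C)(C)C)[C@H](O[Si](C)(C)C(C)(C)C)CC=C | intermediate
16 | ozonide (1,2,4-trioxolane) of 15 | C[C@H](O[Si](CC)(CC)CC)C(=O)[C@H]1C[C@@H]1[C@H](O[Si](C)(C)C(C)(C)C)[C@H](O[Si](C)(C)C(C)(C)C)CC2OCOO2 | intermediate (not isolated)
17 | (3R,4S)-3,4-bis[(tert-butyldimethylsilyl)oxy]-4-[(1S,2S)-2-[(S)-2-[(triethylsilyl)oxy]propanoyl]cyclopropyl]butanal | C[C@H](O[Si](CC)(CC)CC)C(=O)[C@H]1C[C@@H]1[C@H](O[Si](C)(C)C(C)(C)C)[C@H](O[Si](C)(C)C(C)(C)C)CC=O | intermediate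
18 | methyl bis(2,2,2-trifluoroethyl)phosphonoacetate | COC(=O)CP(=O)(OCC(F)(F)F)OCC(F)(F)F | starting material
19 | methyl (2Z,5R,6S)-5,6-bis[(tert-butyldimethylsilyl)oxy]-6-[(1S,2S)-2-[(S)-2-[(triethylsilyl)oxy]propanoyl]cyclopropyl]hex-2-enoate | C[C@H](O[Si](CC)(CC)CC)C(=O)[C@H]1C[C@@H]1[C@H](O[Si](C)(C)C(C)(C)C)[C@H](O[Si](C)(C)C(C)(C)C)C/C=C\C(=O)OC | intermediate
20 | methyl (2Z,5R,6S)-5,6-bis[(tert-butyldimethylsilyl)oxy]-6-[(1S,2S)-2-[(S)-2-hydroxypropanoyl]cyclopropyl]hex-2-enoate | C[C@H](O)C(=O)[C@H]1C[C@@H]1[C@H](O[Si](C)(C)C(C)(C)C)[C@H](O[Si](C)(C)C(C)(C)C)C/C=C\C(=O)OC | intermediate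
21 | 3-(4-methoxyphenyl)prop-2-ynoic acid | COc1ccc(C#CC(=O)O)cc1 | starting material
22 | (Z)-3-(4-methoxyphenyl)prop-2-enoic acid | COc1ccc(/C=C\C(=O)O)cc1 | intermediate
23 | methyl (2Z,5R,6S)-5,6-bis[(tert-butyldimethylsilyl)oxy]-6-[(1S,2S)-2-[(S)-2-{[(Z)-3-(4-methoxyphenyl)prop-2-enoyl]oxy}propanoyl]cyclopropyl]hex-2-enoate | COc1ccc(/C=C\C(=O)O[C@@H](C)C(=O)[C@H]2C[C@@H]2[C@H](O[Si](C)(C)C(C)(C)C)[C@H](O[Si](C)(C)C(C)(C)C)C/C=C\C(=O)OC)cc1 | intermediate
24 | methyl (2Z,5R,6S)-5,6-dihydroxy-6-[(1S,2S)-2-[(S)-2-{[(Z)-3-(4-methoxyphenyl)prop-2-enoyl]oxy}propanoyl]cyclopropyl]hex-2-enoate | COc1ccc(/C=C\C(=O)O[C@@H](C)C(=O)[C@H]2C[C@@H]2[C@H](O)[C@H](O)C/C=C\C(=O)OC)cc1 | intermediate (not isolated)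
25 | brevipolide I | COc1ccc(/C=C\C(=O)O[C@@H](C)C(=O)[C@H]2C[C@@H]2[C@H](O)[C@H]2CC=CC(=O)O2)cc1 | target

## Step count and risks

Total step count: 15. Longest linear sequence: 14 steps (steps 1–12, 14 and 15, from ethyl (S)-lactate); step 13 is a one-step side branch.

**Most likely to fail, 1: step 9 (key cyclisation).** Enolisation toward C11 would epimerise the lactate centre or give a cyclopentanone by 5-exo alkylation, and the SN2 at the hindered secondary bromide may be slow. The fallback sets out from 13 and comes back at 15, and replaces the ketone enolate by an azaenolate whose regiochemistry is fixed. Bromo ketone 13 is condensed with Me2NNH2 (cat. AcOH, EtOH, 40 °C) to the (E)-N,N-dimethylhydrazone of 13 F1. LiN(iPr)2 in THF (-78 to 0 °C) metalates the hydrazone only at the less substituted α-CH2 (C9), and the azaenolate closes the ring by the same 3-exo-tet displacement with inversion at C7 to give the N,N-dimethylhydrazone of 15 F2. CuCl2 in THF/pH 7 buffer then hydrolyses F2 to ketone 15.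

**Most likely to fail, 2: step 7 (bromide opening).** Attack at C6, participation of the C10 carbonyl in opening the γ,δ-epoxide, or reversion of the bromohydrin would all spoil the double-inversion relay. The fallback sets out from 6 and comes back at 15, and uses a cis-epoxide with a single inversion and no halide.
- Ketone 6 and (Z)-but-2-ene-1,4-diol undergo Z-selective cross-metathesis with the cyclometalated ruthenium catalyst Ru(NO3)(=CH-C6H4-2-OiPr)(C,C-chelating N-adamantyl-N'-(2,6-diisopropylphenyl)imidazolin-2-ylidene) to give (S,Z)-8-hydroxy-2-[(triethylsilyl)oxy]oct-6-en-3-one F3.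
- Sharpless epoxidation (Ti(OiPr)4, D-(-)-DIPT, t-BuOOH) gives the cis-epoxy alcohol (S)-5-[(2S,3R)-3-(hydroxymethyl)oxiran-2-yl]-2-[(triethylsilyl)oxy]pentan-3-one F4.
- Dess–Martin periodinane gives the cis-epoxy aldehyde (2S,3S)-3-[(S)-3-oxo-4-[(triethylsilyl)oxy]pentyl]oxirane-2-carbaldehyde F5.
- Allylboration with 9 and (R)-TRIP (catalyst control reinforced by Felkin–Anh addition) gives the erythro cis-epoxy alcohol (S)-5-[(2S,3R)-3-[(R)-1-hydroxybut-3-en-1-yl]oxiran-2-yl]-2-[(triethylsilyl)oxy]pentan-3-one F6.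
- TBSCl/imidazole gives the tert-butyldimethylsilyl ether of F6 F7.
- LiN(SiMe3)2 (THF, -78 °C to rt) generates the C9 enolate, which opens the cis-epoxide directly at C7 with one inversion to give the cyclopropyl carbinol (S)-1-[(1S,2S)-2-[(1S,2R)-2-[(tert-butyldimethylsilyl)oxy]-1-hydroxypent-4-en-1-yl]cyclopropyl]-2-[(triethylsilyl)oxy]propan-1-one F8.
- TBSOTf/2,6-lutidine silylates C6–OH and gives 15.

**Most likely to fail, 3: step 14 (esterification with the Z-acid).** The activated (Z)-cinnamoyl species can isomerise to E by reversible conjugate addition of DMAP. The fallback sets out from 20 and comes back at 23, and sets the Z geometry after the ester bond is made. Alcohol 20 is esterified with alkynoic acid 21 (2,4,6-trichlorobenzoyl chloride, Et3N, then DMAP, toluene) to the 3-(4-methoxyphenyl)prop-2-ynoate ester of 20 F9, which has no isomerisable double bond in the acyl part. Lindlar semihydrogenation (H2, Pd/CaCO3 poisoned with Pb(OAc)2, quinoline, EtOAc) then gives 23; the conjugated (Z)-enoate is not reduced under these conditions.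

## Further compounds

F1 | step 9 | (E)-N,N-dimethylhydrazone of 13 | C[C@H](O[Si](CC)(CC)CC)/C(=N/N(C)C)CC[C@H](Br)[C@H](O[Si](C)(C)C(C)(C)C)[C@H](O[Si](C)(C)C(C)(C)C)CC=C
F2 | step 9 | (E)-N,N-dimethylhydrazone of 15 | C[C@H](O[Si](CC)(CC)CC)/C(=N/N(C)C)[C@H]1C[C@@H]1[C@H](O[Si](C)(C)C(C)(C)C)[C@H](O[Si](C)(C)C(C)(C)C)CC=C
F3 | step 7 | (S,Z)-8-hydroxy-2-[(triethylsilyl)oxy]oct-6-en-3-one | C[C@H](O[Si](CC)(CC)CC)C(=O)CC/C=C\CO
F4 | step 7 | (S)-5-[(2S,3R)-3-(hydroxymethyl)oxiran-2-yl]-2-[(triethylsilyl)oxy]pentan-3-one | C[C@H](O[Si](CC)(CC)CC)C(=O)CC[C@@H]1O[C@@H]1CO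
F5 | step 7 | (2S,3S)-3-[(S)-3-oxo-4-[(triethylsilyl)oxy]pentyl]oxirane-2-carbaldehyde | C[C@H](O[Si](CC)(CC)CC)C(=O)CC[C@@H]1O[C@@H]1C=O
F6 | step 7 | (S)-5-[(2S,3R)-3-[(R)-1-hydroxybut-3-en-1-yl]oxiran-2-yl]-2-[(triethylsilyl)oxy]pentan-3-one | C[C@H](O[Si](CC)(CC)CC)C(=O)CC[C@@H]1O[C@@H]1[C@H](O)CC=C
F7 | step 7 | tert-butyldimethylsilyl ether of F6 | C[C@H](O[Si](CC)(CC)CC)C(=O)CC[C@@H]1O[C@@H]1[C@H](O[Si](C)(C)C(C)(C)C)CC=C
F8 | step 7 | (S)-1-[(1S,2S)-2-[(1S,2R)-2-[(tert-butyldimethylsilyl)oxy]-1-hydroxypent-4-en-1-yl]cyclopropyl]-2-[(triethylsilyl)oxy]propan-1-one | C[C@H](O[Si](CC)(CC)CC)C(=O)[C@H]1C[C@@H]1[C@H](O)[C@H](O[Si](C)(C)C(C)(C)C)CC=C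
F9 | step 14 | 3-(4-methoxyphenyl)prop-2-ynoate ester of 20 | COc1ccc(C#CC(=O)O[C@@H](C)C(=O)[C@H]2C[C@@H]2[C@H](O[Si](C)(C)C(C)(C)C)[C@H](O[Si](C)(C)C(C)(C)C)C/C=C\C(=O)OC)cc1
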